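All runs stem from a simulated flask with made-up constants, noise included.

Per millimolar of free monomer charged, you can read one exponent off the earlier runs, so start there.

common to all: initiator 0.5 mol%
- teal: free monomer 14 mM; protic impurity 2.1 mM; run made earlier
- amber: free monomer 32 mM; protic impurity 2.1 mM; run made earlier
- blue: free monomer 21 mM; protic impurity 1.1 mM; run made earlier
- flask: free monomer 21 mM; protic impurity 2.10 mM; time 6.0 d

| run | time / d | free monomer / % | over-reaction product / % | monomer in chains / % |
|---|---|---|---|---|
| teal | 0.250 | 76.2 | 5.4 | 7.0 |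
| teal | 0.417 | 71.9 | 9.1 | 5.8 |
| teal | 0.625 | 68.7 | 14.7 | 2.9 |
| teal | 1.04 | 65.2 | 16.5 | 0.6 |
| teal | 1.67 | 65.8 | 18.9 | 0.2 |
| teal | 2.50 | 66.4 | 16.6 | 0 |
| teal | 4.00 | 65.8 | 20.3 | 0 |
| amber | 0.250 | 65.0 | 12.9 | 15.8 |
| amber | 0.417 | 60.0 | 22.4 | 11.9 |
| amber | 0.625 | 56.6 | 31.4 | 7.5 |
| amber | 1.04 | 54.7 | 39.9 | 3.0 |
| amber | 1.67 | 51.6 | 41.4 | 0.5 |
| amber | 2.50 | 51.2 | 41.5 | 1.4 |
| amber | 4.00 | 53.6 | 41.2 | 0.4 |
| blue | 0.625 | 67.6 | 23.0 | 5.9 |
| blue | 1.25 | 65.5 | 28.3 | 1.6 |
| blue | 2.00 | 64.5 | 27.5 | 0.5 |
| blue | 3.00 | 65.9 | 30.2 | 0 |
| blue | 4.00 | 66.7 | 29.7 | 0.5 |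

(standard deviation of a reading: 1 percentage point)

- where most of what was charged as free monomer, at 6.0 d is found (free monomer / monomer in chains / over-reaction product)
- the largest share itself, whichever of these holds it, in percent of the free monomer charged

- on the list of suspects stand: free monomer + initiator -> living end + monomer in chains; free monomer + living end -> monomer in chains + living end; monomer in chains + living end -> free monomer + living end; living end -> dead end; monomer in chains -> over-reaction product; protic impurity + free monomer -> quenched substrate

The protic impurity takes free monomer one for one: at the end of the teal run, free monomer plus over-reaction product reads 86.1%, against 85.0% left once [protic impurity] is subtracted from [free monomer]. Call that remainder the available share. But the readings flatten, with free monomer near 66.0% in teal, 52.1% in amber and 65.7% in blue, so I read the living ends as dying out while free monomer still stands, and I take its loss as pseudo-first-order in free monomer, with a finite dose of living ends. Initiator stands at 0.5 mol% of the charge, so that dose should grow with [free monomer]. Dividing the logarithm of available over final share by the charge gives 0.0181 mM⁻¹ for teal, about the same as amber's 0.0182 mM⁻¹, and 0.0174 mM⁻¹ for blue. Their mean, 0.0179 mM⁻¹, is the burn-out coefficient, that logarithm per millimolar charged.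

For the flask, the available share is 90.0% and the exponent 0.376, so I expect 61.8% free monomer. Put back into the balance, that leaves 28.2% as over-reaction product, less than the free monomer.

The forecast also names free monomer, at 62%: “the equilibrium monomer level is negligible”.

The flask gives free monomer at 62.0%.

    free monomer + initiator → living end + monomer in chains (k = 0.0480 M⁻¹ s⁻¹)
    free monomer + living end → monomer in chains + living end, rate k2*[living end]*[free monomer] (k = 0.160 M⁻¹ s⁻¹)
    monomer in chains + living end → free monomer + living end, rate k3*[living end] as long as [monomer in chains] is above zero (k = 1.80 × 10⁻⁴ s⁻¹)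
    living end → dead end (k = 4.30 × 10⁻⁵ s⁻¹)
    monomer in chains → over-reaction product (k = 5.00 × 10⁻⁵ s⁻¹)
    protic impurity + free monomer → quenched substrate (k = 0.0130 M⁻¹ s⁻¹)

With 3.6 mM of protic impurity and its other charges and time as in this flask, a neighbour flask has an available share of 82.9%, and the same exponent gives 56.9%, where that neighbour flask shows 56.9%. This flask reads 62.0% free monomer at 3.00 d and 62.0% at 6.00 d, with living end down to 2.29 × 10⁻¹¹ mM. Ten times the time makes no difference to free monomer in this flask: it stands at 62.0% at 60.0 d.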